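## Retrosynthetic overview

1. The only C–C bond made is aryl–CH2: docos-1-ene 1 and 2-bromo-3-methylphenol 2 are joined through borane 3 (B-alkyl Suzuki–Miyaura) to give phenol 4.
2. All other disconnections are ring C–O bonds. The oxygen para to the OH of 4 comes from methanol (4 → 5 → para-quinone monoketal 6, dearomatisation with trivalent iodine).
3. Key step: the C–OMe bond ortho to that OH is traced back to ketal 6. A new acid-triggered transfer of methanol to the CH carbon alpha to the carbonyl gives arene 7. The regiochemistry is fixed because the only free carbonyl of 6 is the oxygen next to the docosyl chain.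
4. The last C=O comes from oxidation of 7 with loss of the para methyl ether, giving quinone 8.
5. No ring is formed: the benzene ring of 2 is carried through and becomes the quinone ring of 8.

Assumption: the side chain of the SMILES is read as unbranched docosyl (22 carbons); the target has no stereocentre and no stereogenic double bond, so it is one achiral compound and no step needs stereocontrol.

## Route

Step 1
Reactants: 1 docos-1-ene; 2 2-bromo-3-methylphenol
Product: 4 2-docosyl-3-methylphenol, via B-docosyl-9-BBN 3 (not isolated)
Conditions: 1 (1.3 equiv), 9-BBN (1.3 equiv), THF, 0 °C to rt; then 2, Pd(OAc)2 (3 mol %), SPhos (6 mol %), K3PO4 (3 equiv), H2O, 65 °C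
Reagents that add atoms: none
Why: Hydroboration of the terminal alkene with 9-BBN is anti-Markovnikov, and the primary alkylborane 3 then couples with the aryl bromide in a B-alkyl Suzuki–Miyaura reaction (the SPhos–palladium catalyst tolerates the two ortho substituents and the free phenol, present as its phenoxide), so the unbranched chain lands on the carbon between OH and CH3; no stereocentre is formed.

Step 2
Reactants: 4 2-docosyl-3-methylphenol
Product: 6 2-docosyl-4,4-dimethoxy-3-methylcyclohexa-2,5-dien-1-one, via 2-docosyl-4-methoxy-3-methylphenol 5 (not isolated)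
Conditions: PhI(OAc)2 (2.2 equiv), MeOH/CH2Cl2 (2:1), 0 °C to rt
Reagents that add atoms: methanol, CO
Why: This is the Pelter-type oxidative dearomatisation of a para-unsubstituted phenol with trivalent iodine in methanol: the first equivalent of PhI(OAc)2 delivers methanol to the free para position (5) and the second turns this 4-methoxyphenol into monoketal 6, which stores the para oxygen as a ketal and leaves the original phenol oxygen, the one next to the docosyl chain, as the only carbonyl; no stereocentre is formed.

Step 3
Reactants: 6 2-docosyl-4,4-dimethoxy-3-methylcyclohexa-2,5-dien-1-one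
Product: 8 3-docosyl-5-methoxy-2-methylcyclohexa-2,5-diene-1,4-dione, via 2-docosyl-4,6-dimethoxy-3-methylphenol 7 (not isolated)
Conditions: MeOH (10 equiv), TfOH (2 mol %), (CF3)2CHOH/CH2Cl2 (1:1), 3 Å MS, 25 °C; then 2,6-lutidine (5 mol %), PhI(OAc)2 (1.1 equiv), MeCN/H2O (4:1), 0 °C
Reagents that add atoms: methanol, CO; water, O
Why: Proposed new method: acid ionises the allylic ketal of 6 to a 4-methoxyphenoxenium-type oxocarbenium ion whose positive charge is shared by the ketal carbon and the two carbons alpha to the carbonyl; methanol capture at the ketal carbon only regenerates 6 and capture at the docosyl-bearing alpha carbon cannot aromatise and reverts, whereas capture at the CH alpha carbon (an SN2′-type substitution of the allylic ketal) is made irreversible by tautomerisation to arene 7, so the new C–OMe bond forms only ortho to the oxygen that neighbours the docosyl chain, and the known aqueous PhI(OAc)2 oxidation of a 4-methoxyphenol then delivers water to the para carbon, expels methanol and gives quinone 8 without any stereocentre; the closest known reaction type is the acid-promoted SN2′ substitution of quinone monoketals by carbon pi-nucleophiles at the carbon alpha to the carbonyl, not yet shown with an alcohol as nucleophile.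

## Compound list

1 | docos-1-ene | CCCCCCCCCCCCCCCCCCCCC=C | starting material
2 | 2-bromo-3-methylphenol | Cc1cccc(O)c1Br | starting material
3 | 9-docosyl-9-borabicyclo[3.3.1]nonane (B-docosyl-9-BBN) | CCCCCCCCCCCCCCCCCCCCCCB1C2CCCC1CCC2 | intermediate (not isolated)
4 | 2-docosyl-3-methylphenol | CCCCCCCCCCCCCCCCCCCCCCc1c(C)cccc1O | intermediate
5 | 2-docosyl-4-methoxy-3-methylphenol | CCCCCCCCCCCCCCCCCCCCCCc1c(C)c(OC)ccc1O | intermediate (not isolated)
6 | 2-docosyl-4,4-dimethoxy-3-methylcyclohexa-2,5-dien-1-one | CCCCCCCCCCCCCCCCCCCCCCC1=C(C)C(OC)(OC)C=CC1=O | intermediate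
7 | 2-docosyl-4,6-dimethoxy-3-methylphenol | CCCCCCCCCCCCCCCCCCCCCCc1c(C)c(OC)cc(OC)c1O | intermediate (not isolated)
8 | 3-docosyl-5-methoxy-2-methylcyclohexa-2,5-diene-1,4-dione (achiral) | CCCCCCCCCCCCCCCCCCCCCCC1=C(C)C(=O)C=C(OC)C1=O | target

## Step count and risks

Total step count: 3. Longest linear sequence: 3 steps (2 → 4 → 6 → 8; 1 enters in step 1).

Steps most likely to fail, in order of risk:

Step 3, the proposed new step, is the most uncertain. Methanol could instead add to the enone in Michael fashion (beta to the carbonyl), which after aromatisation would put the methoxy group on the wrong side of the ring. The cation could also lose a benzylic proton to a quinone methide, or traces of water could hydrolyse 6 to the methoxy-free quinone. The fallback uses known chemistry, sets out from 6 and comes back at 8. Weitz–Scheffer epoxidation of the only unsubstituted enone double bond of 6 (H2O2, LiOH, MeOH/THF, 0 °C) gives racemic cis-fused 3-docosyl-5,5-dimethoxy-4-methyl-7-oxabicyclo[4.1.0]hept-3-en-2-one F1. NaOMe in MeOH at 50 °C opens the epoxy ketone at the carbon alpha to the carbonyl, and the beta-hydroxy ketone dehydrates to the alpha-methoxy enone 2-docosyl-4,4,6-trimethoxy-3-methylcyclohexa-2,5-dien-1-one F2. The ketal is inert to base, so the two ring oxygens stay distinct. 1 M HCl in THF at 0 °C then hydrolyses the ketal of F2 to 8.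

Step 2 can lose material to ortho attack of methanol or to over-oxidation, because the phenol must be oxidised twice in one flask. The fallback sets out from 4 and comes back at 5, which is then isolated. Para-selective bromination of 4 with NBS in MeCN at 0 °C gives 4-bromo-2-docosyl-3-methylphenol F3. An Ullmann-type C–O coupling (NaOMe, CuI, DMF/MeOH, 110 °C) converts F3 into 5, so the para oxygen is installed at a C–Br bond and not by dearomatisation. Compound 5 then needs only 1.1 equiv PhI(OAc)2 in MeOH to reach 6, which is the well-behaved half of step 2.

Step 1 couples a bromide flanked by OH and CH3, so oxidative addition may be slow and beta-hydride elimination or protodeboronation of 3 may compete. The fallback sets out from 2 and comes back at 4, with reversed polarity and without palladium or borane. MOMCl and iPr2NEt in CH2Cl2 give 2-bromo-1-(methoxymethoxy)-3-methylbenzene F4. Insertion of Mg in THF gives the aryl Grignard reagent, and Li2CuCl4-catalysed alkylation with purchased 1-bromodocosane (Kochi-type coupling, THF, 0 °C to rt) gives 2-docosyl-1-(methoxymethoxy)-3-methylbenzene F5. HCl in MeOH removes the acetal to give 4.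

## Further compounds

F1 | step 3 | 3-docosyl-5,5-dimethoxy-4-methyl-7-oxabicyclo[4.1.0]hept-3-en-2-one (racemate, cis-fused, one enantiomer drawn) | CCCCCCCCCCCCCCCCCCCCCCC1=C(C)C(OC)(OC)[C@H]2O[C@H]2C1=O
F2 | step 3 | 2-docosyl-4,4,6-trimethoxy-3-methylcyclohexa-2,5-dien-1-one | CCCCCCCCCCCCCCCCCCCCCCC1=C(C)C(OC)(OC)C=C(OC)C1=O
F3 | step 2 | 4-bromo-2-docosyl-3-methylphenol | CCCCCCCCCCCCCCCCCCCCCCc1c(C)c(Br)ccc1O
F4 | step 1 | 2-bromo-1-(methoxymethoxy)-3-methylbenzene | Cc1cccc(OCOC)c1Br
F5 | step 1 | 2-docosyl-1-(methoxymethoxy)-3-methylbenzene | CCCCCCCCCCCCCCCCCCCCCCc1c(C)cccc1OCOC
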